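Readings and results are calculated on assumed constants; scatter was added.

Follow one molecule of starting material through Sunday's flask, the flask asked about, and ask its chances at each fork.

the same everywhere: starting material 0.10 M

| flask | first nucleophile | second nucleophile | protic impurity | remark | time |
|---|---|---|---|---|---|
| Sunday's | 0.20 M | 0.050 M | 0.050 M | the very flask that is asked about, followed so far |  |
| Thursday's | 0.30 M | 0.050 M | 0.050 M | run made earlier |  |
| flask | 0.200 M | 0.0500 M | 0.0500 M |  | 15 d |

Sunday's run (percent of the starting material charged)

| time / h | other capture product / % | target / % |
|---|---|---|
| 3.00 | 3.2 | 3.9 |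
| 5.00 | 4.7 | 5.8 |
| 8.00 | 6.5 | 7.7 |
| 12.0 | 8.8 | 10.8 |
| 20.0 | 13.0 | 14.4 |
| 30.0 | 15.5 | 16.5 |
| 40.0 | 17.7 | 18.8 |

Thursday's run (percent of the starting material charged)

| time / d | other capture product / % | target / % |
|---|---|---|
| 1.67 | 14.5 | 23.0 |
| 3.00 | 17.8 | 27.3 |
| 5.00 | 19.2 | 29.7 |
| 6.00 | 19.8 | 29.8 |
| 8.00 | 20.1 | 30.0 |
| 10.0 | 19.6 | 30.6 |

(readings scatter by 0.3 percentage points)

- share of other capture product in other capture product plus target at 40 min
- share of other capture product in other capture product plus target at 15 h
- share of other capture product in other capture product plus target at 15 d

Once the molecule is intermediate, it meets two partners, and its odds o of becoming other capture product rather than target are F·[second nucleophile]/[free first nucleophile]; its share is then o/(1+o). Sunday's early reading at 3.00 h, each figure good to 0.3 percentage points, gives F = 3.28 if both nucleophiles are taken at their charges. I call F the fork factor, a selectivity factor: the readiness of the intermediate for second nucleophile over first.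

Two versions of Sunday's flask can be done in the head. In the first, the fork stays as charged: o = 0.821, a share of 45.1%. In the second, the fork stands from the start as it does late on: the increments between 20.0 h and 40.0 h read o = 1.07, higher than the first, a share of 51.6%. With second nucleophile near 0.0347 M there, F implies about 0.106 M of free first nucleophile.

Sunday's flask drifts from the first version towards the second. By 20.0 h Sunday's capture reads 27.4%, about half of the 50.2% read at the end of Thursday's run, which had more first nucleophile. Taking it as my assumption that Sunday's flask levels off like Thursday's, I weigh the two versions about equally and commit to about 45.1% at 40 min, about 48.4% at 15 d, and a value between them at 15 h.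

The forecast says 44%, 46% and 48.5%, holding for the time after 40 h that “second nucleophile depletion offsets dormancy”.

The flask gives 46.0%, 47.6% and 48.3%. At 1.50 d that flask holds 56.3% of its charge of first nucleophile as such and 65.6% of its charge of second, so F puts the fork at o = 0.956, between the two versions .

    starting material ⇌ intermediate (K = 0.0830, k = 0.0311 /h)
    first nucleophile + intermediate → target (k = 36.3 /M/h)
    second nucleophile + intermediate → other capture product (k = 123 /M/h)
    starting material + protic impurity → quenched substrate (k = 3.84 /M/h)
    first nucleophile ⇌ dormant form (K = 0.670, k = 0.0296 /h)
    intermediate → decomposed reagent (k = 0.0466 /h)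

In a neighbour flask charged with 0.34 M of first nucleophile, its other charges as in the flask asked about, F gives 32.6% for the as-charged version, and scaling the late odds by the charges gives 38.6%. That neighbour gives 33.4% at 40 min and 36.9% at 15 d.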